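**Retrosynthetic overview**

- Target 19 ⇐ tetra-O-benzyl ether 18 (hydrogenolysis); 18 ⇐ dibromide 16 + dimethylzinc 17, forming both Cα–CH3 bonds of the two 2-methylbutanoyl ketones in one nickel/pybox-catalysed Negishi methylation.
- Feature used: each stereocentre is the α-carbon (C2) of the acyl chain on C8 of a chroman ring, a CH bearing CH3, C2H5 and the aryl ketone C=O. A radical at this carbon is planar and conjugated with the carbonyl, so both C–Br epimers give the same intermediate; the two centres lie on opposite sides of the bridging CH and are set independently.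
- 16 ⇐ 13 (double α-bromination through the enol silane) ⇐ 12 (four O-benzylations) ⇐ two molecules of monomer 8 + 6-methylheptanal 9, joined at C6 of each chroman.
- 8 ⇐ phloroglucinol 1, butanoyl chloride 2 and 2-methylbut-3-en-2-ol 5. A temporary O4 benzyl ether makes the acylphloroglucinol symmetric, so the pyran ring can only close onto the oxygen ortho to the ketone (8-acyl chroman, C6 left free).
- Ring order: the benzene rings come from 1; the dihydropyran ring of each chroman is closed in step 3, before dimerisation; no ring is formed afterwards.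

Key step: step 8

Remark on stereochemistry: in 18 and 19 the bridging carbon carries two identical aryl groups and is not stereogenic. Dibromide 16 has four stereoisomers (an enantiomeric pair plus two forms with unlike C–Br centres, which differ at the then pseudoasymmetric bridge carbon); all are used together.

Remark on the ligand: the antipode of the pybox ligand that furnishes R at the acyl α-carbon is the one used. A test on the benzylated monomeric bromo ketone is run to show which this is.

Remark on numbering: partly converted congeners of the multi-site steps 6 to 9 are not numbered separately.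

**Route**

Step 1
Reactants: 1 phloroglucinol; 2 butanoyl chloride
Product: 3 1-(2,4,6-trihydroxyphenyl)butan-1-one
Conditions: AlCl3 (3.5 equiv), PhNO2/CH2Cl2, 0 °C → 60 °C; aq. HCl work-up
Reagents that add atoms: none
Why: Friedel–Crafts acylation of the symmetric, strongly activated triphenol should stop after one acylation because the ketone deactivates the ring.

Step 2
Reactants: 3 1-(2,4,6-trihydroxyphenyl)butan-1-one
Product: 4 1-[4-(benzyloxy)-2,6-dihydroxyphenyl]butan-1-one
Conditions: BnBr (1.0 equiv), K2CO3 (1.0 equiv), DMF, 0 °C → rt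
Reagents that add atoms: benzyl bromide, BrCc1ccccc1
Why: Williamson etherification with one equivalent of halide should go to O4, the most acidic and least hindered phenol (para to the ketone), since the 2- and 6-hydroxyls are hydrogen-bonded to or shielded by the carbonyl; over-alkylated material is removed by chromatography.

Step 3
Reactants: 4 1-[4-(benzyloxy)-2,6-dihydroxyphenyl]butan-1-one; 5 2-methylbut-3-en-2-ol
Product: 7 1-[5-(benzyloxy)-7-hydroxy-2,2-dimethylchroman-8-yl]butan-1-one, via C3-prenyl phenol 6 (not isolated)
Conditions: 5 (1.1 equiv), BF3·OEt2 (1 equiv), 1,4-dioxane, rt → 60 °C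
Reagents that add atoms: none
Why: Friedel–Crafts prenylation at C3 (equivalent to C5 by symmetry) followed by acid-catalysed Markovnikov addition of the adjacent free 2-OH to the prenyl alkene should close the 2,2-dimethylchroman ring; as O4 is benzylated, only the ring oxygen ortho to the ketone can form.

Step 4
Reactants: 7 1-[5-(benzyloxy)-7-hydroxy-2,2-dimethylchroman-8-yl]butan-1-one
Product: 8 1-(5,7-dihydroxy-2,2-dimethylchroman-8-yl)butan-1-one
Conditions: H2 (1 atm), 10 % Pd/C, EtOAc, rt
Reagents that add atoms: none
Why: hydrogenolysis of the aryl benzyl ether over palladium on carbon under neutral conditions should leave the chelated, electron-rich aryl ketone and the chroman untouched.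

Step 5
Reactants: 8 1-(5,7-dihydroxy-2,2-dimethylchroman-8-yl)butan-1-one (two molecules); 9 6-methylheptanal
Product: 12 1,1'-[(6-methylheptane-1,1-diyl)bis(5,7-dihydroxy-2,2-dimethylchroman-6,8-diyl)]dibutan-1-one, via benzylic carbinol 10 (not isolated), via ortho-quinone methide 11 (not isolated)
Conditions: 8 (2.05 equiv), 9 (1 equiv), p-TsOH·H2O (10 mol %), ClCH2CH2Cl, 50 °C
Reagents that add atoms: none
Why: acid-catalysed phenol–aldehyde condensation (Friedel–Crafts hydroxyalkylation at C6, the only free ring position, flanked by two hydroxyls; dehydration to the ortho-quinone methide; conjugate addition of a second molecule of 8) should give the 1,1-diarylalkane, and no oligomer can form because each monomer has one reactive carbon.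

Step 6
Reactants: 12 1,1'-[(6-methylheptane-1,1-diyl)bis(5,7-dihydroxy-2,2-dimethylchroman-6,8-diyl)]dibutan-1-one
Product: 13 1,1'-[(6-methylheptane-1,1-diyl)bis(5,7-bis(benzyloxy)-2,2-dimethylchroman-6,8-diyl)]dibutan-1-one
Conditions: BnBr (6 equiv), Cs2CO3 (6 equiv), Bu4NI (10 mol %), DMF, rt → 50 °C
Reagents that add atoms: benzyl bromide, BrCc1ccccc1
Why: Williamson etherification with a caesium phenoxide in a dipolar aprotic solvent favours O-alkylation; carbonate does not enolise the ketones and every ring carbon is substituted, so all four phenols should be capped.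

Step 7
Reactants: 13 1,1'-[(6-methylheptane-1,1-diyl)bis(5,7-bis(benzyloxy)-2,2-dimethylchroman-6,8-diyl)]dibutan-1-one
Product: 16 1,1'-[(6-methylheptane-1,1-diyl)bis(5,7-bis(benzyloxy)-2,2-dimethylchroman-6,8-diyl)]bis(2-bromobutan-1-one) as the mixture of all four C–Br stereoisomers, via dilithium bis-enolate 14 (not isolated), via bis(trimethylsilyl enol ether) 15 (not isolated)
Conditions: LiN(SiMe3)2 (2.5 equiv), THF, −78 °C; Me3SiCl (3 equiv), −78 → 0 °C; then NBS (2.1 equiv), THF, −78 → 0 °C, dark
Reagents that add atoms: N-bromosuccinimide, O=C1CCC(=O)N1Br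
Why: each ketone has a single enolisable side, and bromination of the enol silane with N-bromosuccinimide should deliver one bromine per ketone under neutral conditions that spare the benzyl ethers and the acid-sensitive diarylmethine; the two C–Br centres form without control, which the next step does not need.

Step 8
Reactants: 16 bis(2-bromobutanoyl) tetra-O-benzyl dimer (all four stereoisomers); 17 dimethylzinc
Product: 18 (2R,2'R)-1,1'-[(6-methylheptane-1,1-diyl)bis(5,7-bis(benzyloxy)-2,2-dimethylchroman-6,8-diyl)]bis(2-methylbutan-1-one)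
Conditions: 17 (1.6 equiv) premixed with ZnBr2 (1.6 equiv) in THF, NiCl2·glyme (20 mol %), iPr-pybox [2,6-bis(4-isopropyl-4,5-dihydrooxazol-2-yl)pyridine] (26 mol %, antipode giving the 2R,2'R product), glyme/THF/DMA, −30 °C
Reagents that add atoms: none
Why: Proposed new method: a monovalent nickel–pybox complex abstracts bromine from either C–Br epimer to give a planar, carbonyl-stabilised secondary α-keto radical, which is captured by the chiral divalent methylnickel complex formed by transmetalation from zinc, and reductive elimination from the resulting trivalent nickel alkyl methyl species forms the Cα–CH3 bond and returns monovalent nickel; the cycle then repeats at the second ketone. The closest known reaction type is the nickel/pybox-catalysed enantioconvergent Negishi coupling of racemic α-bromo ketones with arylzinc halides and of racemic α-bromo amides with alkylzinc halides; methyl transfer to an α-bromo ketone, and its use at two sites of one molecule, has not been shown. No ring is closed; two C(sp3)–C(sp3) bonds are formed. Each new stereocentre (the α-carbon of each acyl chain, both R) is set by the chiral ligand at radical capture and reductive elimination, the C–Br configuration having been erased in the radical, so all four stereoisomers of 16 converge on one product. The step needs ligand-controlled enantioselection at two remote, independent sites (a minor S centre ends up mainly in the R,S diastereomers, which raises the enantiomeric purity of the R,R product at the cost of material) and chemoselectivity for coupling over bromine–zinc exchange, β-hydride loss and enolisation; this is served by converting dimethylzinc into the milder methylzinc bromide, by the low temperature, and by the benzyl ethers, which remove O5 and O7 as internal nucleophiles and proton sources.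

Step 9
Reactants: 18 (2R,2'R)-tetra-O-benzyl dimer
Product: 19 (2R,2'R)-1,1'-[(6-methylheptane-1,1-diyl)bis(5,7-dihydroxy-2,2-dimethylchroman-6,8-diyl)]bis(2-methylbutan-1-one)
Conditions: H2 (1 atm), 10 % Pd/C, EtOAc, rt
Reagents that add atoms: none
Why: hydrogenolysis of the four aryl benzyl ethers is neutral, so the enolisable α-stereocentres and the diarylmethine bridge should be preserved.

**Compound list**

1 | phloroglucinol | Oc1cc(O)cc(O)c1 | starting material
2 | butanoyl chloride | CCCC(=O)Cl | starting material
3 | 1-(2,4,6-trihydroxyphenyl)butan-1-one | CCCC(=O)c1c(O)cc(O)cc1O | intermediate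
4 | 1-[4-(benzyloxy)-2,6-dihydroxyphenyl]butan-1-one | CCCC(=O)c1c(O)cc(OCc2ccccc2)cc1O | intermediate
5 | 2-methylbut-3-en-2-ol | CC(C)(O)C=C | starting material
6 | 1-[4-(benzyloxy)-2,6-dihydroxy-3-(3-methylbut-2-en-1-yl)phenyl]butan-1-one (not isolated) | CCCC(=O)c1c(O)cc(OCc2ccccc2)c(CC=C(C)C)c1O | intermediate
7 | 1-[5-(benzyloxy)-7-hydroxy-2,2-dimethylchroman-8-yl]butan-1-one | CCCC(=O)c1c(O)cc(OCc2ccccc2)c2c1OC(C)(C)CC2 | intermediate
8 | 1-(5,7-dihydroxy-2,2-dimethylchroman-8-yl)butan-1-one | CCCC(=O)c1c(O)cc(O)c2c1OC(C)(C)CC2 | intermediate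
9 | 6-methylheptanal | CC(C)CCCCC=O | starting material
10 | racemic 1-[5,7-dihydroxy-6-(1-hydroxy-6-methylheptyl)-2,2-dimethylchroman-8-yl]butan-1-one (not isolated) | CCCC(=O)c1c(O)c(C(O)CCCCC(C)C)c(O)c2c1OC(C)(C)CC2 | intermediate
11 | 8-butanoyl-5-hydroxy-2,2-dimethyl-6-(6-methylheptylidene)-3,4-dihydro-2H-chromen-7(6H)-one, ortho-quinone methide (not isolated) | CCCC(=O)C1=C2OC(C)(C)CCC2=C(O)C(=CCCCCC(C)C)C1=O | intermediate
12 | 1,1'-[(6-methylheptane-1,1-diyl)bis(5,7-dihydroxy-2,2-dimethylchroman-6,8-diyl)]dibutan-1-one | CCCC(=O)c1c(O)c(C(CCCCC(C)C)c2c(O)c3c(c(C(=O)CCC)c2O)OC(C)(C)CC3)c(O)c2c1OC(C)(C)CC2 | intermediate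
13 | 1,1'-[(6-methylheptane-1,1-diyl)bis(5,7-bis(benzyloxy)-2,2-dimethylchroman-6,8-diyl)]dibutan-1-one | CCCC(=O)c1c(OCc2ccccc2)c(C(CCCCC(C)C)c2c(OCc3ccccc3)c3c(c(C(=O)CCC)c2OCc2ccccc2)OC(C)(C)CC3)c(OCc2ccccc2)c2c1OC(C)(C)CC2 | intermediate
14 | dilithium bis-enolate of 13 (not isolated) | CCC=C(O[Li])c1c(OCc2ccccc2)c(C(CCCCC(C)C)c2c(OCc3ccccc3)c3c(c(C(O[Li])=CCC)c2OCc2ccccc2)OC(C)(C)CC3)c(OCc2ccccc2)c2c1OC(C)(C)CC2 | intermediate
15 | bis(trimethylsilyl enol ether) of 13, enol geometry not defined (not isolated) | CCC=C(O[Si](C)(C)C)c1c(OCc2ccccc2)c(C(CCCCC(C)C)c2c(OCc3ccccc3)c3c(c(C(O[Si](C)(C)C)=CCC)c2OCc2ccccc2)OC(C)(C)CC3)c(OCc2ccccc2)c2c1OC(C)(C)CC2 | intermediate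
16 | 1,1'-[(6-methylheptane-1,1-diyl)bis(5,7-bis(benzyloxy)-2,2-dimethylchroman-6,8-diyl)]bis(2-bromobutan-1-one), all four C–Br stereoisomers | CCC(Br)C(=O)c1c(OCc2ccccc2)c(C(CCCCC(C)C)c2c(OCc3ccccc3)c3c(c(C(=O)C(Br)CC)c2OCc2ccccc2)OC(C)(C)CC3)c(OCc2ccccc2)c2c1OC(C)(C)CC2 | intermediate
17 | dimethylzinc | C[Zn]C | starting material
18 | (2R,2'R)-1,1'-[(6-methylheptane-1,1-diyl)bis(5,7-bis(benzyloxy)-2,2-dimethylchroman-6,8-diyl)]bis(2-methylbutan-1-one) | CC[C@@H](C)C(=O)c1c(OCc2ccccc2)c(C(CCCCC(C)C)c2c(OCc3ccccc3)c3c(c(C(=O)[C@H](C)CC)c2OCc2ccccc2)OC(C)(C)CC3)c(OCc2ccccc2)c2c1OC(C)(C)CC2 | intermediate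
19 | (2R,2'R)-1,1'-[(6-methylheptane-1,1-diyl)bis(5,7-dihydroxy-2,2-dimethylchroman-6,8-diyl)]bis(2-methylbutan-1-one) | CC[C@@H](C)C(=O)c1c(O)c(C(CCCCC(C)C)c2c(O)c3c(c(C(=O)[C@H](C)CC)c2O)OC(C)(C)CC3)c(O)c2c1OC(C)(C)CC2 | target

**Step count**

Total steps: 9. Longest linear sequence: 9 steps (1 → 19).

**Steps most likely to fail**

1. Step 8 (proposed new method). What may go wrong:
   - nickel-mediated bromine–zinc exchange could reduce the C–Br bonds instead of coupling them;
   - the α-keto radical could abstract hydrogen from the neighbouring benzylic OCH2 group;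
   - enantioselection could fall short at one of the two sites, leaving R,S diastereomers that are hard to separate because the centres are remote.

   Fallback by known chemistry, setting out from phloroglucinol 1 and rejoining the route at target 19: commercial (R)-2-methylbutanoic acid is converted with oxalyl chloride into (R)-2-methylbutanoyl chloride F1. Friedel–Crafts acylation of 1 with F1 (AlCl3) should give (R)-2-methyl-1-(2,4,6-trihydroxyphenyl)butan-1-one F2. Mono-benzylation at O4 as in step 2 gives (R)-1-[4-(benzyloxy)-2,6-dihydroxyphenyl]-2-methylbutan-1-one F3. Annulation with 5 as in step 3 gives (R)-1-[5-(benzyloxy)-7-hydroxy-2,2-dimethylchroman-8-yl]-2-methylbutan-1-one F4. Hydrogenolysis gives (R)-1-(5,7-dihydroxy-2,2-dimethylchroman-8-yl)-2-methylbutan-1-one F5. Acid-catalysed condensation of two molecules of F5 with 9, as in step 5, then gives 19 directly. The known weak point is erosion of configuration under AlCl3, to be followed by chiral HPLC.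

2. Step 6. What may go wrong: etherification of the four doubly flanked phenols (two of them chelated to the ketones) could stay incomplete, or the base could fragment the diarylmethine bridge before the phenoxides are capped. Fallback with a smaller, acid-removable group, setting out from 12 and rejoining at 19: MOMCl, K2CO3, acetone, reflux should give the tetrakis(methoxymethyl) ether of 12, F6. Bromination as in step 7 gives the tetrakis(methoxymethyl) bis(2-bromobutanoyl) dimer F7. The coupling of step 8 gives the (2R,2'R)-tetrakis(methoxymethyl) ether of the target, F8. Methanolic HCl at rt then releases 19.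

3. Step 7. What may go wrong: double enolisation of the two hindered, twisted aryl ketones could be incomplete, or bromine could be transferred to the electron-rich core or the bridge. Fallback without enolate or enol silane, setting out from 13 and rejoining at 16: direct bromination of the ketone enols with CuBr2 (4.4 equiv) in refluxing EtOAc/CHCl3, a base-free halogen transfer that gives 16 in one operation; no new compound arises (F0).

**Further compounds**

F1 | step 8 | (R)-2-methylbutanoyl chloride | CC[C@@H](C)C(Cl)=O
F2 | step 8 | (R)-2-methyl-1-(2,4,6-trihydroxyphenyl)butan-1-one | CC[C@@H](C)C(=O)c1c(O)cc(O)cc1O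
F3 | step 8 | (R)-1-[4-(benzyloxy)-2,6-dihydroxyphenyl]-2-methylbutan-1-one | CC[C@@H](C)C(=O)c1c(O)cc(OCc2ccccc2)cc1O
F4 | step 8 | (R)-1-[5-(benzyloxy)-7-hydroxy-2,2-dimethylchroman-8-yl]-2-methylbutan-1-one | CC[C@@H](C)C(=O)c1c(O)cc(OCc2ccccc2)c2c1OC(C)(C)CC2
F5 | step 8 | (R)-1-(5,7-dihydroxy-2,2-dimethylchroman-8-yl)-2-methylbutan-1-one | CC[C@@H](C)C(=O)c1c(O)cc(O)c2c1OC(C)(C)CC2
F6 | step 6 | 1,1'-[(6-methylheptane-1,1-diyl)bis(5,7-bis(methoxymethoxy)-2,2-dimethylchroman-6,8-diyl)]dibutan-1-one | CCCC(=O)c1c(OCOC)c(C(CCCCC(C)C)c2c(OCOC)c3c(c(C(=O)CCC)c2OCOC)OC(C)(C)CC3)c(OCOC)c2c1OC(C)(C)CC2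
F7 | step 6 | 1,1'-[(6-methylheptane-1,1-diyl)bis(5,7-bis(methoxymethoxy)-2,2-dimethylchroman-6,8-diyl)]bis(2-bromobutan-1-one), all C–Br stereoisomers | CCC(Br)C(=O)c1c(OCOC)c(C(CCCCC(C)C)c2c(OCOC)c3c(c(C(=O)C(Br)CC)c2OCOC)OC(C)(C)CC3)c(OCOC)c2c1OC(C)(C)CC2
F8 | step 6 | (2R,2'R)-1,1'-[(6-methylheptane-1,1-diyl)bis(5,7-bis(methoxymethoxy)-2,2-dimethylchroman-6,8-diyl)]bis(2-methylbutan-1-one) | CC[C@@H](C)C(=O)c1c(OCOC)c(C(CCCCC(C)C)c2c(OCOC)c3c(c(C(=O)[C@H](C)CC)c2OCOC)OC(C)(C)CC3)c(OCOC)c2c1OC(C)(C)CC2
F0 | step 7 | none | none
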